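## Analysis of the target

Target 14 is a 2,3-trans-dihydroflavonol built on a chroman-4-one. Ring A (C4a, C5, C6, C7, C8, C8a) carries a free hydroxyl at C5, a methoxy group at C7 and a 3-methylbut-2-enyl (prenyl) group at C8, while ring C (O1, C2, C3, C4, C4a, C8a) holds the C4 ketone and bears ring B, a 4-hydroxy-3-methoxyphenyl group, at C2. The two stereocenters are adjacent, C2 (R) and C3 (R), and they place the C2 aryl group and the C3 hydroxyl on opposite faces of ring C, the diequatorial trans arrangement. The C2–O1 bond is β to the ketone and benzylic to an electron-rich ring, so an enolate at C3 or the phenoxide of ring B can open ring C and scramble C2. The C3 ketol can epimerise or be oxidised to the flavonol, and the trisubstituted prenyl alkene tolerates neither strong acid nor electrophilic oxidants nor hydrogenation. The synthesis is hard on three counts: fixing the absolute configuration of a labile benzylic ether carbon, raising C3 to the alcohol level without touching the prenyl alkene, and placing the prenyl group at C8 and not at C6. The strategy rests on C2 being a methine bonded to O1 and to ring B with exactly one hydrogen, so that it can be traced back to the CH2 of an ordinary O1-benzyl ether and the C2–C3 bond can be made by inserting a carbene at C3 into one of the two enantiotopic benzylic C–H bonds.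

## Retrosynthetic reasoning

**14 from 13 (two O–Si bonds).** Both phenols, O5 and the ring B oxygen, are unmasked last because free phenols would quench a carbene and an enolate. Both carry the same triisopropylsilyl group, so one buffered fluoride treatment removes them without acid reaching the prenyl group or base reaching the C2–O1 bond. The forward step must keep the phenols protonated as they are released.

**13 from 11 (C3–O bond).** The C3 hydroxyl is cut off to leave flavanone 11, which is oxidised through its enolate 12. An N-sulfonyloxaziridine is chosen as the oxidant because it reacts with enolates only and ignores the prenyl alkene. The forward step must add oxygen to the enolate face opposite the C2 aryl group and must be faster than ring opening of 12.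

**11 from 10 (C2–C3 bond, the central cut).** Cutting C2–C3 leaves a carbene at C3 and a C–H bond at C2, that is, diazoketone 10 with a plain benzyl ether on O1. This cut is preferred to the O1–C2 cut (oxa-Michael closure of a chalcone) because that closure is reversible under base and gives no lasting control of C2. The insertion is irreversible, runs under neutral conditions and makes ring C and the C2 stereocenter in one event, under control of a chiral dirhodium tetracarboxylate (each rhodium divalent).

**10 from 8 (C3=N bond).** The diazo group is removed to give methyl ketone 8. The forward reaction is a deacylative diazo transfer through the trifluoroacetyl derivative 9, so the diazoketone need not be built from a crowded, electron-rich benzoyl chloride.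

**8 from 4 and 7 (O1–CH2 bond).** Cutting the benzyl ether gives phenol 4 and ring B alcohol 7, which makes the route convergent. The forward etherification must be neutral, because 8 is a 4-oxybenzyl ether sensitive to acid and carries two aryl silyl ethers sensitive to base. A redox condensation of the Mitsunobu type meets this.

**7 from 6 from 5 (functional group changes on ring B).** Alcohol 7 comes from aldehyde 6 by hydride reduction, and 6 from vanillin 5 by silylation of the phenol. A silyl group is chosen on this oxygen so that it leaves together with the one on O5.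

**4 from 3 (O5–Si bond).** The silyl ether on the future O5 is cut to give diol 3. In 3 one hydroxyl is flanked by the acetyl and prenyl groups and the other by acetyl and hydrogen, so a bulky silyl chloride should take the less hindered one. The hindered hydroxyl next to the prenyl group is then left free to become O1, which fixes the prenyl group at C8.

**3 from 1 and 2 (C8–CH2 bond).** The prenyl group is cut off to give ketone 1 and prenyl bromide 2. The two free ring positions of 1 are equivalent by symmetry, so C-alkylation raises no regiochemical question. The forward step only has to favour carbon over oxygen and one alkylation over two.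

## Alternatives that were turned down

Alternative 1: Ring A would be assembled from acyclic pieces by a cyclobutenone–alkyne benzannulation, which cuts C8a–C8, C6–C7 and C4a–C8a. In the forward direction 3-ethoxycyclobut-2-en-1-one A2 is heated with the ynol ether 1-methoxy-5-methylhex-4-en-1-yne A3. Four-electron ring opening of A2 gives a vinylketene, which adds to A3 in a [2+2] sense. A second ring opening, six-electron closure and tautomerisation would then deliver 5-ethoxy-3-methoxy-2-(3-methylbut-2-enyl)phenol A1.
- For it: the prenyl group is placed next to the future O1 by the connectivity of A3, with no selectivity question, and the three oxygens of ring A come out differentiated. On regiochemical certainty it is at least as strong as the chosen route.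
- Against it: the key step touches neither ring C nor a stereocenter. A1 still needs acylation between its hydroxyl and ethoxy groups, and then the whole flavanonol problem (C2 configuration, C3 oxidation) remains.
- Against it: the ethyl ether that A2 brings in sits on the future O5 and would have to be cleaved selectively beside two methyl ethers, by a Lewis acid that also threatens the prenyl alkene.
- Against it: A3 is a sensitive ynol ether that must be made.
- Comparison: the chosen strategy buys ring A as ketone 1 and places the prenyl group in one step on a symmetric substrate. It spends its effort on the bond that creates C2.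

Alternative 2: Ring A would be folded onto a preformed ring C by an intramolecular Claisen condensation, which cuts C4a–C5. The substrate is the dihydropyranone ester methyl 4-[(2R,3R)-3-(tert-butyldimethylsilyloxy)-2-[3-methoxy-4-(methoxymethoxy)phenyl]-4-oxo-2,3-dihydropyran-6-yl]-3-methoxy-7-methylocta-2,6-dienoate A5. Mg(OMe)2 would deprotonate A5 at the carbon that becomes C8, and the dienolate would attack the ester carbon through C4a. Loss of the ester methoxy group and tautomerisation would aromatise ring A to (2R,3R)-3-(tert-butyldimethylsilyloxy)-5-hydroxy-7-methoxy-2-[3-methoxy-4-(methoxymethoxy)phenyl]-8-(3-methylbut-2-enyl)chroman-4-one A4, a doubly protected form of 14.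
- For it: both stereocenters and the C3 oxygen are in place before ring A exists, so no oxidation is needed next to the prenyl group, and the C5 hydroxyl of A4 emerges free. On these two points it is stronger than the chosen route, which must hydroxylate a base-sensitive flavanone.
- Against it: A5 is a long linear construction (a 2,3-trans dihydropyranone, then a side chain with a defined enol ether geometry that lets the ester reach C4a).
- Against it: the basic key step acts on a ketone with an acidic C3–H and a β C2–O1 bond, so epimerisation at C3 and ring opening compete with the condensation.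
- Comparison: the chosen strategy is convergent and short, with ring A bought, and confines base to one low-temperature step.

Alternative 3: Ring C would be closed by olefin metathesis, which cuts C3=C4. The substrate is the diene 2-ethenyl-5-methoxy-1-(methoxymethoxy)-3-[(1S)-1-[3-methoxy-4-(methoxymethoxy)phenyl]prop-2-enoxy]-4-(3-methylbut-2-enyl)benzene A7. The second-generation Grubbs catalyst would join the vinyl group on C4a and the vinyl group on C2 of A7, with extrusion of the two terminal methylene groups. The product would be the flav-3-ene (2S)-7-methoxy-2-[3-methoxy-4-(methoxymethoxy)phenyl]-5-(methoxymethoxy)-8-(3-methylbut-2-enyl)-2H-chromene A6.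
- For it: the closure is highly predictable, C2 is set earlier from an enantioenriched allylic alcohol, and acetal protection on O5 is allowed. On reliability of the ring closure itself it is stronger than a carbene insertion.
- Against it: the prenyl alkene on C8 of A7 sits ortho to O1 and can close a seven-membered ring with the allyl ether vinyl group.
- Against it: A7 is an ether of a 4-alkoxyphenyl allyl carbinol that ionises easily, and A6 can racemise by reversible six-electron ring opening.
- Against it: A6 needs two further oxidation events (at C3 and C4), by reagents that do not distinguish the C3=C4 alkene from the prenyl alkene.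
- Comparison: the chosen strategy forms ring C at the ketone oxidation level. Its single later oxidation uses a reagent specific for enolates.

Key step: step 7

## Route

Assumption: the enantiomer of Rh2(PTTL)4 is chosen to select the benzylic hydrogen that leads to the 2S product, and ketone 1 is treated as a catalogue compound.

Step 1
Reactants: 1 1-(2,6-dihydroxy-4-methoxyphenyl)ethanone; 2 prenyl bromide (1-bromo-3-methylbut-2-ene)
Product: 3 1-[2,6-dihydroxy-4-methoxy-3-(3-methylbut-2-enyl)phenyl]ethanone
Conditions: KOH (10% aq), 2 (0.9 equiv), 0 °C → rt
Reagents that add atoms: none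
Why: C-alkylation of an ambident resorcinol-type phenoxide; water solvates the oxygens and directs the allylic bromide to the ring carbon that is ortho and para to the two phenoxides. The two free positions of 1 are equivalent, so only one mono-C-prenyl product can form, and a deficit of 2 limits double alkylation.

Step 2
Reactants: 3 1-[2,6-dihydroxy-4-methoxy-3-(3-methylbut-2-enyl)phenyl]ethanone
Product: 4 1-[2-hydroxy-4-methoxy-3-(3-methylbut-2-enyl)-6-(triisopropylsilyloxy)phenyl]ethanone
Conditions: TIPSCl (1.05 equiv), imidazole, DMF, 0 °C → rt
Reagents that add atoms: triisopropylsilyl chloride, CC(C)[Si](Cl)(C(C)C)C(C)C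
Why: Sterically controlled mono-silylation; the bulky silyl chloride should take the hydroxyl flanked only by the acetyl group and a ring hydrogen. The remaining hydroxyl, wedged between acetyl and prenyl and hydrogen-bonded to the ketone, should silylate much more slowly.

Step 3
Reactants: 5 vanillin (4-hydroxy-3-methoxybenzaldehyde)
Product: 6 3-methoxy-4-(triisopropylsilyloxy)benzaldehyde
Conditions: TIPSCl, imidazole, DMF, rt
Reagents that add atoms: triisopropylsilyl chloride, CC(C)[Si](Cl)(C(C)C)C(C)C
Why: Standard silylation of a phenol; the silyl ether survives all later steps and is removed together with the one on O5.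

Step 4
Reactants: 6 3-methoxy-4-(triisopropylsilyloxy)benzaldehyde
Product: 7 [3-methoxy-4-(triisopropylsilyloxy)phenyl]methanol
Conditions: NaBH4, MeOH–THF, 0 °C
Reagents that add atoms: none
Why: Borohydride reduction of an aryl aldehyde; the short, cold reaction leaves the aryl silyl ether untouched.

Step 5
Reactants: 4 1-[2-hydroxy-4-methoxy-3-(3-methylbut-2-enyl)-6-(triisopropylsilyloxy)phenyl]ethanone; 7 [3-methoxy-4-(triisopropylsilyloxy)phenyl]methanol
Product: 8 1-[4-methoxy-2-[3-methoxy-4-(triisopropylsilyloxy)benzyloxy]-3-(3-methylbut-2-enyl)-6-(triisopropylsilyloxy)phenyl]ethanone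
Conditions: PPh3, DIAD, THF, 0 °C → rt
Reagents that add atoms: none
Why: Mitsunobu etherification; the ortho-acyl phenol is acidic enough to protonate the betaine, and the primary, electron-rich benzylic oxyphosphonium is displaced readily by the phenoxide. The neutral conditions spare both aryl silyl ethers and the acid-labile 4-oxybenzyl ether.

Step 6
Reactants: 8 1-[4-methoxy-2-[3-methoxy-4-(triisopropylsilyloxy)benzyloxy]-3-(3-methylbut-2-enyl)-6-(triisopropylsilyloxy)phenyl]ethanone
Product: 10 2-diazo-1-[4-methoxy-2-[3-methoxy-4-(triisopropylsilyloxy)benzyloxy]-3-(3-methylbut-2-enyl)-6-(triisopropylsilyloxy)phenyl]ethanone, via trifluoroacetyl diketone 9 (not isolated)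
Conditions: LiN(SiMe3)2, THF, −78 °C; CF3CO2CH2CF3, −78 °C; AcOH quench, aqueous wash, concentrate; then MsN3, Et3N, H2O (1 equiv), MeCN, rt
Reagents that add atoms: methanesulfonyl azide, CS(=O)(=O)N=[N+]=[N-]; 2,2,2-trifluoroethyl trifluoroacetate, O=C(OCC(F)(F)F)C(F)(F)F (its CF3CO group is present only in 9)
Why: Detrifluoroacetylative diazo transfer; the kinetic lithium enolate of the methyl ketone is trifluoroacetylated, and the activated diketone 9, taken on crude, accepts the diazo group from the sulfonyl azide and loses the trifluoroacetyl group to the sulfonamide. The cold, brief enolate stage and the mild acetic acid quench should leave the hindered silyl ethers and the benzyl ether in place.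

Step 7
Reactants: 10 2-diazo-1-[4-methoxy-2-[3-methoxy-4-(triisopropylsilyloxy)benzyloxy]-3-(3-methylbut-2-enyl)-6-(triisopropylsilyloxy)phenyl]ethanone
Product: 11 (2S)-7-methoxy-2-[3-methoxy-4-(triisopropylsilyloxy)phenyl]-8-(3-methylbut-2-enyl)-5-(triisopropylsilyloxy)chroman-4-one
Conditions: Rh2(PTTL)4 (1 mol %, enantiomer giving (2S)-11), CH2Cl2, 0 °C, slow addition of 10
Reagents that add atoms: none
Why: Rh2(PTTL)4, dirhodium tetrakis[N-phthaloyl-tert-leucinate] with each rhodium divalent, takes up the diazo carbon of 10 and expels N2 to give an electrophilic dirhodium carbene at C3, which inserts into one benzylic C–H bond of the O1–CH2–aryl group through a concerted three-centre transition state with hydride-transfer character, forming C2–C3 and releasing the catalyst. The closest known reaction type is the dirhodium-carboxylate-catalysed intramolecular C–H insertion of ortho-alkoxyaryl diazoketones to chroman-4-ones, together with carbene insertion into benzylic C–H bonds of benzyl ethers under N-phthaloyl amino acid catalysts. Ring C closes as a six-membered ring by 1,6-insertion (C3 onto C2 across C4, C4a, C8a and O1); a 1,5-insertion cannot occur because the fifth atom is O1. The C2 stereocenter is set by the catalyst alone: the phthalimido walls of the four tert-leucinate ligands form a chiral pocket that presents only one of the two enantiotopic benzylic hydrogens to the carbene, and the neutral medium keeps the base-labile C2 centre from scrambling afterwards. The selectivity needed is insertion over attack of the carbene on the O1 lone pair, which would give a five-membered oxonium ylide and then a 1,2-benzyl shift to a benzofuranone. The substrate favours insertion because the electron-rich ring B and O1 make the C–H bond hydridic, while O1 is a weakly basic aryl ether oxygen conjugated to the acylated ring and flanked by the C8 prenyl group. The O5 silyl group is bulky and has no C–H bond on the atom next to oxygen, and the prenyl alkene lies meta to the acyl group where the carbene cannot reach it. Slow addition keeps the diazo concentration low and suppresses carbene dimerisation.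

Step 8
Reactants: 11 (2S)-7-methoxy-2-[3-methoxy-4-(triisopropylsilyloxy)phenyl]-8-(3-methylbut-2-enyl)-5-(triisopropylsilyloxy)chroman-4-one
Product: 13 (2R,3R)-3-hydroxy-7-methoxy-2-[3-methoxy-4-(triisopropylsilyloxy)phenyl]-8-(3-methylbut-2-enyl)-5-(triisopropylsilyloxy)chroman-4-one, via sodium enolate 12 (not isolated)
Conditions: NaN(SiMe3)2 (1.1 equiv), THF, −78 °C; 2-(phenylsulfonyl)-3-phenyloxaziridine, −78 °C; AcOH quench at −78 °C
Reagents that add atoms: 2-(phenylsulfonyl)-3-phenyloxaziridine, O=S(=O)(c1ccccc1)N1OC1c1ccccc1
Why: Enolate hydroxylation with an N-sulfonyloxaziridine (Davis oxidation); the oxidant transfers oxygen to the C3 enolate carbon and does not react with the prenyl alkene at this temperature. The new C3 stereocenter is set by the substrate: the oxidant approaches the enolate face opposite the C2 aryl group, giving the trans (2R,3R) ketol, which is also the more stable isomer. A sodium enolate is used to limit addition to the sulfonimine by-product, and the cold acid quench limits ring opening.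

Step 9
Reactants: 13 (2R,3R)-3-hydroxy-7-methoxy-2-[3-methoxy-4-(triisopropylsilyloxy)phenyl]-8-(3-methylbut-2-enyl)-5-(triisopropylsilyloxy)chroman-4-one
Product: 14 (2R,3R)-3,5-dihydroxy-2-(4-hydroxy-3-methoxyphenyl)-7-methoxy-8-(3-methylbut-2-enyl)chroman-4-one
Conditions: Bu4NF (2.5 equiv), AcOH (2.5 equiv), THF, 0 °C
Reagents that add atoms: none
Why: Fluoride-mediated cleavage of the two aryl silyl ethers, which is fast because phenoxides are good leaving groups from silicon. Acetic acid protonates each phenoxide as it forms, so that neither the ring B phenoxide nor a C3 enolate can open ring C or epimerise C2 and C3; the prenyl group and the ketol are not affected.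

## Compound list

1 | 1-(2,6-dihydroxy-4-methoxyphenyl)ethanone | CC(=O)c1c(O)cc(OC)cc1O | starting material
2 | prenyl bromide (1-bromo-3-methylbut-2-ene) | CC(C)=CCBr | starting material
3 | 1-[2,6-dihydroxy-4-methoxy-3-(3-methylbut-2-enyl)phenyl]ethanone | CC(=O)c1c(O)cc(OC)c(CC=C(C)C)c1O | intermediate
4 | 1-[2-hydroxy-4-methoxy-3-(3-methylbut-2-enyl)-6-(triisopropylsilyloxy)phenyl]ethanone | CC(=O)c1c(O[Si](C(C)C)(C(C)C)C(C)C)cc(OC)c(CC=C(C)C)c1O | intermediate
5 | vanillin (4-hydroxy-3-methoxybenzaldehyde) | COc1cc(C=O)ccc1O | starting material
6 | 3-methoxy-4-(triisopropylsilyloxy)benzaldehyde | COc1cc(C=O)ccc1O[Si](C(C)C)(C(C)C)C(C)C | intermediate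
7 | [3-methoxy-4-(triisopropylsilyloxy)phenyl]methanol | COc1cc(CO)ccc1O[Si](C(C)C)(C(C)C)C(C)C | intermediate
8 | 1-[4-methoxy-2-[3-methoxy-4-(triisopropylsilyloxy)benzyloxy]-3-(3-methylbut-2-enyl)-6-(triisopropylsilyloxy)phenyl]ethanone | COc1cc(COc2c(CC=C(C)C)c(OC)cc(O[Si](C(C)C)(C(C)C)C(C)C)c2C(C)=O)ccc1O[Si](C(C)C)(C(C)C)C(C)C | intermediate
9 | 4,4,4-trifluoro-1-[4-methoxy-2-[3-methoxy-4-(triisopropylsilyloxy)benzyloxy]-3-(3-methylbut-2-enyl)-6-(triisopropylsilyloxy)phenyl]butane-1,3-dione | COc1cc(COc2c(CC=C(C)C)c(OC)cc(O[Si](C(C)C)(C(C)C)C(C)C)c2C(=O)CC(=O)C(F)(F)F)ccc1O[Si](C(C)C)(C(C)C)C(C)C | intermediate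
10 | 2-diazo-1-[4-methoxy-2-[3-methoxy-4-(triisopropylsilyloxy)benzyloxy]-3-(3-methylbut-2-enyl)-6-(triisopropylsilyloxy)phenyl]ethanone | COc1cc(COc2c(CC=C(C)C)c(OC)cc(O[Si](C(C)C)(C(C)C)C(C)C)c2C(=O)C=[N+]=[N-])ccc1O[Si](C(C)C)(C(C)C)C(C)C | intermediate
11 | (2S)-7-methoxy-2-[3-methoxy-4-(triisopropylsilyloxy)phenyl]-8-(3-methylbut-2-enyl)-5-(triisopropylsilyloxy)chroman-4-one | COc1cc([C@H]2Oc3c(CC=C(C)C)c(OC)cc(O[Si](C(C)C)(C(C)C)C(C)C)c3C(=O)C2)ccc1O[Si](C(C)C)(C(C)C)C(C)C | intermediate
12 | sodium (2S)-7-methoxy-2-[3-methoxy-4-(triisopropylsilyloxy)phenyl]-8-(3-methylbut-2-enyl)-5-(triisopropylsilyloxy)-2H-chromen-4-olate | COc1cc([C@H]2Oc3c(CC=C(C)C)c(OC)cc(O[Si](C(C)C)(C(C)C)C(C)C)c3C([O-])=C2)ccc1O[Si](C(C)C)(C(C)C)C(C)C.[Na+] | intermediate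
13 | (2R,3R)-3-hydroxy-7-methoxy-2-[3-methoxy-4-(triisopropylsilyloxy)phenyl]-8-(3-methylbut-2-enyl)-5-(triisopropylsilyloxy)chroman-4-one | COc1cc([C@H]2Oc3c(CC=C(C)C)c(OC)cc(O[Si](C(C)C)(C(C)C)C(C)C)c3C(=O)[C@@H]2O)ccc1O[Si](C(C)C)(C(C)C)C(C)C | intermediate
14 | (2R,3R)-3,5-dihydroxy-2-(4-hydroxy-3-methoxyphenyl)-7-methoxy-8-(3-methylbut-2-enyl)chroman-4-one | COc1cc([C@H]2Oc3c(CC=C(C)C)c(OC)cc(O)c3C(=O)[C@@H]2O)ccc1O | target

## Step count and least certain steps

Total: 9 steps. Longest linear sequence: 7 steps (steps 1, 2, 5, 6, 7, 8, 9, from 1 to 14); steps 3 and 4 form the two-step side branch from 5 to 7.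

**Step 7 (key step).** The most likely failure is attack of the carbene on the O1 lone pair, giving a five-membered oxonium ylide and a 1,2-shift of the benzyl group; an acceptor-only carbene is very electrophilic and the ether oxygen is only five atoms away. The second risk is poor discrimination between the two benzylic hydrogens, because such a reactive carbene has an early transition state.

Fallback, from 4 back to 11 by conjugate addition to a chromone: Phenol 4 is heated with Me2NCH(OMe)2 in toluene to give the enaminone (E)-3-(dimethylamino)-1-[2-hydroxy-4-methoxy-3-(3-methylbut-2-enyl)-6-(triisopropylsilyloxy)phenyl]prop-2-en-1-one F1. On warming with AcOH in CH2Cl2, F1 cyclises with loss of its dimethylamino group to 7-methoxy-8-(3-methylbut-2-enyl)-5-(triisopropylsilyloxy)chromen-4-one F2. Ring B is supplied from purchased 4-bromo-2-methoxyphenol, which is silylated (TIPSCl, imidazole) to (4-bromo-2-methoxyphenoxy)triisopropylsilane F3. Bromine–lithium exchange on F3 with n-BuLi, then B(OiPr)3 and aqueous work-up, gives [3-methoxy-4-(triisopropylsilyloxy)phenyl]boronic acid F4. Enantioselective conjugate addition of F4 to F2 uses Pd(OCOCF3)2 (divalent palladium), the tert-butyl pyridine-oxazoline ligand of the enantiomeric series that delivers the 2S product, NH4PF6 and water in 1,2-dichloroethane at 60 °C. It should give 11, where the route resumes at step 8.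

**Step 8.** Two processes threaten the enolate: β-elimination of the O1 aryloxide, which opens ring C and erodes the C2 configuration on reclosure, and transfer of the silyl group from O5 to the neighbouring enolate oxygen. Both are driven by the free enolate.

Fallback, from 11 back to 13 without a free enolate: Ketone 11 is converted with Me3SiOTf and Et3N in CH2Cl2 (−78 → 0 °C) into the silyl enol ether [(2S)-7-methoxy-2-[3-methoxy-4-(triisopropylsilyloxy)phenyl]-8-(3-methylbut-2-enyl)-5-(triisopropylsilyloxy)-2H-chromen-4-yl]oxy-trimethylsilane F5. F5 is oxidised with one equivalent of dimethyldioxirane at −78 °C (Rubottom oxidation); the enol ether is much more nucleophilic than the prenyl alkene. This should give (2R,3R)-7-methoxy-2-[3-methoxy-4-(triisopropylsilyloxy)phenyl]-8-(3-methylbut-2-enyl)-5-(triisopropylsilyloxy)-3-(trimethylsilyloxy)chroman-4-one F6, with oxygen delivered anti to the C2 aryl group. Citric acid in MeOH then removes the trimethylsilyl group from F6 and gives 13.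

**Step 1.** O-Alkylation and a second alkylation compete with mono-C-alkylation, because the phenoxide is ambident and the product is as nucleophilic as the starting material.

Fallback, from 1 back to 3 by rearrangement: Ketone 1 is mono-O-alkylated with methyl 2-methylbut-3-en-2-yl carbonate under Pd(PPh3)4 (zerovalent palladium) in THF to give 1-[2-hydroxy-4-methoxy-6-(2-methylbut-3-en-2-yloxy)phenyl]ethanone F7. Heating F7 in N,N-diethylaniline (aromatic Claisen rearrangement) moves the allyl unit with inversion to the only ortho position bearing hydrogen and gives 3.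

**Step 2.** Silylation may not discriminate well enough between the two hydroxyls, or may go on to the bis-silyl ether. Silylation of the hydroxyl next to the prenyl group would later place the prenyl group at C6.

Fallback, from 1 back to 4, with the order of silylation and prenylation reversed: Symmetric ketone 1 is mono-silylated (TIPSCl, 1 equiv, imidazole, DMF) to 1-[2-hydroxy-4-methoxy-6-(triisopropylsilyloxy)phenyl]ethanone F8, in which the two hydroxyls of 1 are equivalent so that only one mono-ether can form. The remaining phenol of F8 is O-alkylated with methyl 2-methylbut-3-en-2-yl carbonate under Pd(PPh3)4 (zerovalent palladium) in THF to give 1-[4-methoxy-2-(2-methylbut-3-en-2-yloxy)-6-(triisopropylsilyloxy)phenyl]ethanone F9. Aromatic Claisen rearrangement of F9 in hot N,N-diethylaniline delivers the prenyl group to the ring carbon next to the oxygen it leaves, so the freed hydroxyl is by necessity the one beside the prenyl group, and the product is 4. The route resumes at step 5.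

**Step 5.** The chelated, doubly flanked phenol may react slowly, so that the activated benzylic alcohol is consumed by alkylation of the hydrazide by-product.

Fallback, from 7 and 4 back to 8 by Williamson alkylation: Alcohol 7 is converted with MsCl and Et3N, then LiCl, into 4-(chloromethyl)-2-methoxy-1-(triisopropylsilyloxy)benzene F10. F10 alkylates 4 with K2CO3 and Bu4NI in acetone at rt to give 8.

## Further compounds

F1 | step 7 | (E)-3-(dimethylamino)-1-[2-hydroxy-4-methoxy-3-(3-methylbut-2-enyl)-6-(triisopropylsilyloxy)phenyl]prop-2-en-1-one | CN(C)/C=C/C(=O)c1c(O[Si](C(C)C)(C(C)C)C(C)C)cc(OC)c(CC=C(C)C)c1O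
F2 | step 7 | 7-methoxy-8-(3-methylbut-2-enyl)-5-(triisopropylsilyloxy)chromen-4-one | O=c1ccoc2c(CC=C(C)C)c(OC)cc(O[Si](C(C)C)(C(C)C)C(C)C)c12
F3 | step 7 | (4-bromo-2-methoxyphenoxy)triisopropylsilane | COc1cc(Br)ccc1O[Si](C(C)C)(C(C)C)C(C)C
F4 | step 7 | [3-methoxy-4-(triisopropylsilyloxy)phenyl]boronic acid | COc1cc(B(O)O)ccc1O[Si](C(C)C)(C(C)C)C(C)C
F5 | step 8 | [(2S)-7-methoxy-2-[3-methoxy-4-(triisopropylsilyloxy)phenyl]-8-(3-methylbut-2-enyl)-5-(triisopropylsilyloxy)-2H-chromen-4-yl]oxy-trimethylsilane | COc1cc([C@H]2Oc3c(CC=C(C)C)c(OC)cc(O[Si](C(C)C)(C(C)C)C(C)C)c3C(O[Si](C)(C)C)=C2)ccc1O[Si](C(C)C)(C(C)C)C(C)C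
F6 | step 8 | (2R,3R)-7-methoxy-2-[3-methoxy-4-(triisopropylsilyloxy)phenyl]-8-(3-methylbut-2-enyl)-5-(triisopropylsilyloxy)-3-(trimethylsilyloxy)chroman-4-one | COc1cc([C@H]2Oc3c(CC=C(C)C)c(OC)cc(O[Si](C(C)C)(C(C)C)C(C)C)c3C(=O)[C@@H]2O[Si](C)(C)C)ccc1O[Si](C(C)C)(C(C)C)C(C)C
F7 | step 1 | 1-[2-hydroxy-4-methoxy-6-(2-methylbut-3-en-2-yloxy)phenyl]ethanone | CC(=O)c1c(O)cc(OC)cc1OC(C)(C)C=C
F8 | step 2 | 1-[2-hydroxy-4-methoxy-6-(triisopropylsilyloxy)phenyl]ethanone | CC(=O)c1c(O)cc(OC)cc1O[Si](C(C)C)(C(C)C)C(C)C
F9 | step 2 | 1-[4-methoxy-2-(2-methylbut-3-en-2-yloxy)-6-(triisopropylsilyloxy)phenyl]ethanone | CC(=O)c1c(OC(C)(C)C=C)cc(OC)cc1O[Si](C(C)C)(C(C)C)C(C)C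
F10 | step 5 | 4-(chloromethyl)-2-methoxy-1-(triisopropylsilyloxy)benzene | COc1cc(CCl)ccc1O[Si](C(C)C)(C(C)C)C(C)C
A1 | alternative 1 | 5-ethoxy-3-methoxy-2-(3-methylbut-2-enyl)phenol | CCOc1cc(O)c(CC=C(C)C)c(OC)c1
A2 | alternative 1 | 3-ethoxycyclobut-2-en-1-one | CCOC1=CC(=O)C1
A3 | alternative 1 | 1-methoxy-5-methylhex-4-en-1-yne | COC#CCC=C(C)C
A4 | alternative 2 | (2R,3R)-3-(tert-butyldimethylsilyloxy)-5-hydroxy-7-methoxy-2-[3-methoxy-4-(methoxymethoxy)phenyl]-8-(3-methylbut-2-enyl)chroman-4-one | COc1cc([C@H]2Oc3c(CC=C(C)C)c(OC)cc(O)c3C(=O)[C@@H]2O[Si](C)(C)C(C)(C)C)ccc1OCOC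
A5 | alternative 2 | methyl 4-[(2R,3R)-3-(tert-butyldimethylsilyloxy)-2-[3-methoxy-4-(methoxymethoxy)phenyl]-4-oxo-2,3-dihydropyran-6-yl]-3-methoxy-7-methylocta-2,6-dienoate | COC(=O)C=C(OC)C(CC=C(C)C)C1=CC(=O)[C@H](O[Si](C)(C)C(C)(C)C)[C@@H](c2ccc(OCOC)c(OC)c2)O1
A6 | alternative 3 | (2S)-7-methoxy-2-[3-methoxy-4-(methoxymethoxy)phenyl]-5-(methoxymethoxy)-8-(3-methylbut-2-enyl)-2H-chromene | COc1cc([C@H]2Oc3c(CC=C(C)C)c(OC)cc(OCOC)c3C=C2)ccc1OCOC
A7 | alternative 3 | 2-ethenyl-5-methoxy-1-(methoxymethoxy)-3-[(1S)-1-[3-methoxy-4-(methoxymethoxy)phenyl]prop-2-enoxy]-4-(3-methylbut-2-enyl)benzene | COc1cc([C@H](C=C)Oc2c(CC=C(C)C)c(OC)cc(OCOC)c2C=C)ccc1OCOC
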